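**Retrosynthetic overview**
1. Side chain last: C14=C15 by cross-metathesis with methyl methacrylate, and C12–C13 with the C12 stereocentre by catalytic asymmetric allylboration of a C4 carbaldehyde made from the enol triflate of a C4 ketone.
2. The cis-7,8-epoxide comes from catalyst-controlled epoxidation of a (Z)-C7=C8 cyclononene at the ketone stage, before any electron-rich enol ether exists.
3. The nine-membered ring (formed second) is closed by ring-closing metathesis of a 3,4-trans-dialkenyl 2-acetoxyoxan-5-one.
4. That oxanone comes from a 4-alkyl Achmatowicz lactol by a hydroxyl-directed organocatalytic conjugate alkenylboration with dynamic kinetic resolution (sets C11a; C4a and C1 follow by equilibration and anomeric acetylation).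
5. The pyranone ring (formed first) comes from a furfuryl alcohol made by Negishi coupling of 3-bromofuran-2-carbaldehyde.

Assumption: the target is taken exactly as the SMILES specifies, so the 7,8-epoxide is cis on the nine-membered ring (7S,8R) and a Z-configured C7=C8 olefin is its precursor; ring atoms are numbered as in the xenicanes (C1, O2, C3, C4, C4a, C5–C11, C11a; side chain C12–C17).

**Step 1**
Reactants: 1 allylmagnesium bromide; 2 2,3-dibromoprop-1-ene
Product: 3 2-bromohexa-1,5-diene
Conditions: Et2O, 0 °C to 23 °C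
Reagents that add atoms: none
Why: Displacement of the allylic bromide of 2 by the allyl Grignard reagent (the vinylic C–Br bond is inert) is a standard preparation of 2-bromo-1,5-dienes.

**Step 2**
Reactants: 3 2-bromohexa-1,5-diene
Product: 5 hexa-1,5-dien-2-ylboronic acid, via hexa-1,5-dien-2-ylmagnesium bromide 4 (not isolated)
Conditions: Mg turnings, THF, 40 °C; B(OMe)3, −78 °C to 23 °C; 1 M HCl
Reagents that add atoms: trimethyl borate COB(OC)OC; water O
Why: Magnesium insertion into the vinylic C–Br bond, borylation of the alkenyl Grignard reagent and hydrolysis is the standard boronic acid synthesis.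

**Step 3**
Reactants: 6 4-bromo-2-methylbut-1-ene; 7 3-bromofuran-2-carbaldehyde
Product: 10 [3-(3-methylbut-3-en-1-yl)furan-2-yl]methanol, via (3-methylbut-3-en-1-yl)zinc bromide 8 (not isolated), via 3-(3-methylbut-3-en-1-yl)furan-2-carbaldehyde 9 (not isolated)
Conditions: 6, Zn dust, LiCl, THF, 40 °C; then 7, Pd(OAc)2 (2 mol %), SPhos (4 mol %), 23 °C; then MeOH, NaBH4, 0 °C
Reagents that add atoms: none
Why: Negishi sp3–sp2 cross-coupling of the alkylzinc bromide with the activated heteroaryl bromide tolerates the aldehyde, which is then reduced in the same flask by NaBH4.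

**Step 4**
Reactants: 10 [3-(3-methylbut-3-en-1-yl)furan-2-yl]methanol
Product: 11 6-hydroxy-4-(3-methylbut-3-en-1-yl)-2H-pyran-3(6H)-one (racemic, mutarotating lactol)
Conditions: VO(acac)2 (5 mol %), t-BuOOH (1.5 equiv), CH2Cl2, 0 °C to 23 °C
Reagents that add atoms: tert-butyl hydroperoxide CC(C)(C)OO
Why: Achmatowicz oxidative ring expansion, in which the hydroxyl-directed vanadium/hydroperoxide oxidation converts the furfuryl alcohol and leaves the isolated 1,1-disubstituted olefin untouched.

**Step 5**
Reactants: 11 6-hydroxy-4-(3-methylbut-3-en-1-yl)-2H-pyran-3(6H)-one; 5 hexa-1,5-dien-2-ylboronic acid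
Product: 12 (5R)-5-(hexa-1,5-dien-2-yl)-6-hydroxy-4-(3-methylbut-3-en-1-yl)oxan-3-one (C4 epimers, both anomers)
Conditions: 5 (2 equiv), 1-[3,5-bis(trifluoromethyl)phenyl]-3-[trans-2-(2-hydroxybenzylideneamino)cyclohexyl]thiourea (10 mol %, the antipode that furnishes 12), toluene, 23 °C, 48 h; aq. NaHCO3 work-up
Reagents that add atoms: none
Why: Proposed new method: the hemiacetal OH of the racemising lactol condenses with the boronic acid, the iminophenol of the catalyst chelates boron to a chiral tetracoordinate boronate while the thiourea N–H bonds activate the enone carbonyl, and the alkenyl group is transferred intramolecularly to C5 (C11a) on the face syn to the O–B bond; because only the (6R)-lactol boronate fits the catalyst and the lactol enantiomers interconvert by ring–chain tautomerism, this is a dynamic kinetic resolution that sets C11a as R. The closest known reaction type is the thiourea-catalysed hydroxyl-directed conjugate addition of alkenylboronic acids to acyclic γ-hydroxy enones, not yet shown on a cyclic hemiacetal enone, an α-substituted enone or under dynamic kinetic control.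

**Step 6**
Reactants: 12 (5R)-5-(hexa-1,5-dien-2-yl)-6-hydroxy-4-(3-methylbut-3-en-1-yl)oxan-3-one
Product: 13 (2R,3R,4S)-3-(hexa-1,5-dien-2-yl)-4-(3-methylbut-3-en-1-yl)-5-oxooxan-2-yl acetate
Conditions: Ac2O, Et3N, DMAP (10 mol %), CH2Cl2, −40 °C; MeOH quench; then DBU (0.2 equiv), CH2Cl2, 23 °C
Reagents that add atoms: acetic anhydride CC(=O)OC(C)=O
Why: DMAP-catalysed acetylation of the mutarotating lactol traps the more nucleophilic equatorial anomer (Curtin–Hammett), placing OAc trans to the C3 alkenyl group (C1 = R), and DBU then equilibrates the ketone α-centre (C4a) to the all-equatorial 3,4-trans isomer once the acetate has locked C11a against ring opening.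

**Step 7**
Reactants: 13 (2R,3R,4S)-3-(hexa-1,5-dien-2-yl)-4-(3-methylbut-3-en-1-yl)-5-oxooxan-2-yl acetate
Product: 14 (1R,4aS,7Z,11aR)-7-methyl-11-methylidene-4-oxo-1,3,4,4a,5,6,9,10,11,11a-decahydrocyclonona[c]pyran-1-yl acetate
Conditions: second-generation Hoveyda–Grubbs catalyst RuCl2(H2IMes)(=CH-C6H4-2-O-i-Pr) (10 mol %, two portions), toluene (1 mM), 80 °C, argon sparge
Reagents that add atoms: none
Why: Ring-closing olefin metathesis between the terminal vinyl and the isopropenyl-type olefin of the trans-diequatorial side chains closes the nine-membered ring, in which only the Z trisubstituted olefin is free of severe strain (Z-selective closures of xenicane nine-membered rings by this reaction are known), while the exocyclic methylene could only close a four-membered ring.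

**Step 8**
Reactants: 14 (1R,4aS,7Z,11aR)-7-methyl-11-methylidene-4-oxo-1,3,4,4a,5,6,9,10,11,11a-decahydrocyclonona[c]pyran-1-yl acetate
Product: 15 (1R,4aS,7S,8R,11aR)-7,8-epoxy-7-methyl-11-methylidene-4-oxododecahydrocyclonona[c]pyran-1-yl acetate
Conditions: D-fructose-derived Shi ketone (1,2:4,5-di-O-isopropylidene-β-D-erythro-2,3-hexodiulo-2,6-pyranose, 0.3 equiv), Oxone (2KHSO5·KHSO4·K2SO4), NaHCO3/K2CO3 buffer (pH about 9), Bu4NHSO4 (cat.), MeCN–dimethoxymethane–H2O, 0 °C
Reagents that add atoms: potassium peroxymonosulfate [K+].[O-]S(=O)(=O)OO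
Why: Shi asymmetric epoxidation, in which the electrophilic chiral dioxirane prefers the trisubstituted ring olefin over the 1,1-disubstituted methylene and, through the spiro transition state for trisubstituted olefins, delivers oxygen to the face that gives 8R and therefore the (7S,8R) cis-epoxide by catalyst control, at a stage where no enol ether or aldehyde is present.

**Step 9**
Reactants: 15 (1R,4aS,7S,8R,11aR)-7,8-epoxy-7-methyl-11-methylidene-4-oxododecahydrocyclonona[c]pyran-1-yl acetate
Product: 16 (1R,4aS,7S,8R,11aR)-7,8-epoxy-7-methyl-11-methylidene-4-(trifluoromethanesulfonyloxy)-1,4a,5,6,7,8,9,10,11,11a-decahydrocyclonona[c]pyran-1-yl acetate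
Conditions: KN(SiMe3)2 (1.05 equiv), THF, −78 °C; PhNTf2, −78 °C to −20 °C; aq. NH4Cl
Reagents that add atoms: N-phenylbis(trifluoromethanesulfonimide) O=S(=O)(N(c1ccccc1)S(=O)(=O)C(F)(F)F)C(F)(F)F
Why: Enolisation occurs towards C3, the unhindered and oxygen-acidified α-position (C4a is a tertiary ring-fusion carbon), and O-triflation of that enolate gives the C3=C4 enol triflate.

**Step 10**
Reactants: 16 (1R,4aS,7S,8R,11aR)-7,8-epoxy-7-methyl-11-methylidene-4-(trifluoromethanesulfonyloxy)-1,4a,5,6,7,8,9,10,11,11a-decahydrocyclonona[c]pyran-1-yl acetate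
Product: 17 (1R,4aS,7S,8R,11aR)-7,8-epoxy-4-formyl-7-methyl-11-methylidene-1,4a,5,6,7,8,9,10,11,11a-decahydrocyclonona[c]pyran-1-yl acetate
Conditions: Pd(PPh3)4 (5 mol %), LiCl (3 equiv), CO (1 atm), Bu3SnH (1.3 equiv, syringe pump), THF, 50 °C
Reagents that add atoms: carbon monoxide [C-]#[O+]
Why: Palladium-catalysed reductive carbonylation (formylation) of the enol triflate by oxidative addition, CO insertion and hydride transfer from tin gives the vinylogous formate, and LiCl turns the tin by-product into the weakly Lewis acidic chloride so that the epoxide survives.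

**Step 11**
Reactants: 17 (1R,4aS,7S,8R,11aR)-7,8-epoxy-4-formyl-7-methyl-11-methylidene-1,4a,5,6,7,8,9,10,11,11a-decahydrocyclonona[c]pyran-1-yl acetate; 18 allylboronic acid pinacol ester
Product: 19 (1R,4aS,7S,8R,11aR)-7,8-epoxy-4-[(1S)-1-hydroxybut-3-en-1-yl]-7-methyl-11-methylidene-1,4a,5,6,7,8,9,10,11,11a-decahydrocyclonona[c]pyran-1-yl acetate
Conditions: 18 (1.5 equiv), (S)-TRIP phosphoric acid (5 mol %), toluene, 4 Å MS, −30 °C; aq. NaHCO3 work-up
Reagents that add atoms: none
Why: Chiral phosphoric acid-catalysed allylboration proceeds through a chair transition state in which (S)-TRIP activates the boronate and exposes the Si face of the aldehyde, setting C12 as S by catalyst control without a Lewis acid that would open the epoxide or ionise the acetal acetate.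

**Step 12**
Reactants: 19 (1R,4aS,7S,8R,11aR)-7,8-epoxy-4-[(1S)-1-hydroxybut-3-en-1-yl]-7-methyl-11-methylidene-1,4a,5,6,7,8,9,10,11,11a-decahydrocyclonona[c]pyran-1-yl acetate
Product: 20 (1R,4aS,7S,8R,11aR)-4-[(1S)-1-acetoxybut-3-en-1-yl]-7,8-epoxy-7-methyl-11-methylidene-1,4a,5,6,7,8,9,10,11,11a-decahydrocyclonona[c]pyran-1-yl acetate
Conditions: Ac2O, pyridine, DMAP (cat.), CH2Cl2, 0 °C
Reagents that add atoms: acetic anhydride CC(=O)OC(C)=O
Why: Standard DMAP-catalysed acetylation of the secondary alcohol under basic conditions that do not ionise the acid-labile allylic position.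

**Step 13**
Reactants: 20 (1R,4aS,7S,8R,11aR)-4-[(1S)-1-acetoxybut-3-en-1-yl]-7,8-epoxy-7-methyl-11-methylidene-1,4a,5,6,7,8,9,10,11,11a-decahydrocyclonona[c]pyran-1-yl acetate; 21 methyl methacrylate
Product: 22 methyl (2E,5S)-5-acetoxy-5-[(1R,4aS,7S,8R,11aR)-1-acetoxy-7,8-epoxy-7-methyl-11-methylidene-1,4a,5,6,7,8,9,10,11,11a-decahydrocyclonona[c]pyran-4-yl]-2-methylpent-2-enoate (target)
Conditions: 21 (20 equiv), second-generation Hoveyda–Grubbs catalyst RuCl2(H2IMes)(=CH-C6H4-2-O-i-Pr) (10 mol %), CH2Cl2, 40 °C
Reagents that add atoms: none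
Why: Olefin cross-metathesis of the terminal olefin with excess methyl methacrylate gives the thermodynamically favoured E trisubstituted enoate, while the exocyclic methylene, the trisubstituted enol ether and the epoxide do not engage the ruthenium carbene.

**Compound list**
1 | allylmagnesium bromide | C=CC[Mg]Br | starting material
2 | 2,3-dibromoprop-1-ene | C=C(Br)CBr | starting material
3 | 2-bromohexa-1,5-diene | C=C(Br)CCC=C | intermediate
4 | hexa-1,5-dien-2-ylmagnesium bromide | C=C(CCC=C)[Mg]Br | intermediate
5 | hexa-1,5-dien-2-ylboronic acid | C=C(CCC=C)B(O)O | intermediate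
6 | 4-bromo-2-methylbut-1-ene | C=C(C)CCBr | starting material
7 | 3-bromofuran-2-carbaldehyde | O=Cc1occc1Br | starting material
8 | (3-methylbut-3-en-1-yl)zinc bromide | C=C(C)CC[Zn]Br | intermediate
9 | 3-(3-methylbut-3-en-1-yl)furan-2-carbaldehyde | O=Cc1occc1CCC(C)=C | intermediate
10 | [3-(3-methylbut-3-en-1-yl)furan-2-yl]methanol | OCc1occc1CCC(C)=C | intermediate
11 | 6-hydroxy-4-(3-methylbut-3-en-1-yl)-2H-pyran-3(6H)-one (racemic lactol) | OC1OCC(=O)C(CCC(C)=C)=C1 | intermediate
12 | (5R)-5-(hexa-1,5-dien-2-yl)-6-hydroxy-4-(3-methylbut-3-en-1-yl)oxan-3-one (C4 epimers, both anomers) | OC1OCC(=O)C(CCC(C)=C)[C@@H]1C(=C)CCC=C | intermediate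
13 | (2R,3R,4S)-3-(hexa-1,5-dien-2-yl)-4-(3-methylbut-3-en-1-yl)-5-oxooxan-2-yl acetate | CC(=O)O[C@H]1OCC(=O)[C@@H](CCC(C)=C)[C@@H]1C(=C)CCC=C | intermediate
14 | (1R,4aS,7Z,11aR)-7-methyl-11-methylidene-4-oxo-1,3,4,4a,5,6,9,10,11,11a-decahydrocyclonona[c]pyran-1-yl acetate | C=C1CC/C=C(C)\CC[C@@H]2C(=O)CO[C@H](OC(C)=O)[C@@H]12 | intermediate
15 | (1R,4aS,7S,8R,11aR)-7,8-epoxy-7-methyl-11-methylidene-4-oxododecahydrocyclonona[c]pyran-1-yl acetate | C=C1CC[C@H]2O[C@@]2(C)CC[C@@H]2C(=O)CO[C@H](OC(C)=O)[C@@H]12 | intermediate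
16 | (1R,4aS,7S,8R,11aR)-7,8-epoxy-7-methyl-11-methylidene-4-(trifluoromethanesulfonyloxy)-1,4a,5,6,7,8,9,10,11,11a-decahydrocyclonona[c]pyran-1-yl acetate | C=C1CC[C@H]2O[C@@]2(C)CC[C@@H]2C(OS(=O)(=O)C(F)(F)F)=CO[C@H](OC(C)=O)[C@@H]12 | intermediate
17 | (1R,4aS,7S,8R,11aR)-7,8-epoxy-4-formyl-7-methyl-11-methylidene-1,4a,5,6,7,8,9,10,11,11a-decahydrocyclonona[c]pyran-1-yl acetate | C=C1CC[C@H]2O[C@@]2(C)CC[C@@H]2C(C=O)=CO[C@H](OC(C)=O)[C@@H]12 | intermediate
18 | allylboronic acid pinacol ester | C=CCB1OC(C)(C)C(C)(C)O1 | starting material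
19 | (1R,4aS,7S,8R,11aR)-7,8-epoxy-4-[(1S)-1-hydroxybut-3-en-1-yl]-7-methyl-11-methylidene-1,4a,5,6,7,8,9,10,11,11a-decahydrocyclonona[c]pyran-1-yl acetate | C=C1CC[C@H]2O[C@@]2(C)CC[C@@H]2C([C@H](CC=C)O)=CO[C@H](OC(C)=O)[C@@H]12 | intermediate
20 | (1R,4aS,7S,8R,11aR)-4-[(1S)-1-acetoxybut-3-en-1-yl]-7,8-epoxy-7-methyl-11-methylidene-1,4a,5,6,7,8,9,10,11,11a-decahydrocyclonona[c]pyran-1-yl acetate | C=C1CC[C@H]2O[C@@]2(C)CC[C@@H]2C([C@H](CC=C)OC(C)=O)=CO[C@H](OC(C)=O)[C@@H]12 | intermediate
21 | methyl methacrylate | C=C(C)C(=O)OC | starting material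
22 | methyl (2E,5S)-5-acetoxy-5-[(1R,4aS,7S,8R,11aR)-1-acetoxy-7,8-epoxy-7-methyl-11-methylidene-1,4a,5,6,7,8,9,10,11,11a-decahydrocyclonona[c]pyran-4-yl]-2-methylpent-2-enoate | C=C1CC[C@H]2O[C@@]2(C)CC[C@@H]2C([C@H](C/C=C(\C)C(=O)OC)OC(C)=O)=CO[C@H](OC(C)=O)[C@@H]12 | target

**Step count**
Total: 13 steps. Longest linear sequence: 11 steps (steps 3 to 13; the branch through steps 1, 2 and 5 to 13 is equally long).

**Three steps most likely to fail**

Step 5 (the proposed new method). The directed alkenyl transfer has no precedent on a cyclic hemiacetal, on an α-substituted enone, with an α-branched alkenylboronic acid, or under dynamic kinetic control. The fallback uses known chemistry and sets C1 first instead of C11a. It sets out from 11: isothiourea-catalysed dynamic kinetic acetylation ((R)-benzotetramisole, Ac2O, i-Pr2NEt, CHCl3, 0 °C) gives (2R)-4-(3-methylbut-3-en-1-yl)-5-oxo-5,6-dihydro-2H-pyran-2-yl acetate F1. Copper-catalysed conjugate addition of the Grignard reagent 4 (from 3 and Mg as in step 2; CuBr·SMe2 10 mol %, Me3SiCl, THF, −78 °C) then adds the alkenyl group anti to the anomeric acetate. Mild hydrolysis of the silyl enol ether and DBU equilibration of C4a return the route at 13, replacing steps 5 and 6 and the borylation half of step 2.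

Step 8. The intrinsic facial bias of the (Z)-cyclononene is unknown and may override the catalyst, and the anomeric acetate is exposed to a buffered aqueous base. The fallback sets out from 14 and delivers the oxygen by anti addition followed by invertive closure instead of direct oxygen transfer. NBS in aqueous 1,2-dimethoxyethane at 0 °C forms the bromonium ion on the face electrophiles prefer, and water opens it at the tertiary C7 to give (1R,4aS,7S,8S,11aR)-8-bromo-7-hydroxy-7-methyl-11-methylidene-4-oxododecahydrocyclonona[c]pyran-1-yl acetate F2. Ag2O in CH2Cl2 closes the epoxide with inversion at C8 and returns the route at 15. This places the oxygen on the face opposite to the one attacked directly, so it is the remedy if substrate control wins and gives the wrong epoxide.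

Step 11. The aldehyde is a deactivated vinylogous formate, and the product is an acid-labile allylic alcohol on an enol ether. The fallback sets out from 17 and replaces Brønsted acid catalysis by stoichiometric reagent control: commercial (−)-Ipc2B(allyl) in Et2O at −78 °C, with ethanolamine work-up instead of alkaline peroxide to spare the acetal acetate, returns the route at 19. This fallback makes no new compound (F0).

**Further compounds**
F1 | step 5 | (2R)-4-(3-methylbut-3-en-1-yl)-5-oxo-5,6-dihydro-2H-pyran-2-yl acetate | CC(=O)O[C@H]1OCC(=O)C(CCC(C)=C)=C1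
F2 | step 8 | (1R,4aS,7S,8S,11aR)-8-bromo-7-hydroxy-7-methyl-11-methylidene-4-oxododecahydrocyclonona[c]pyran-1-yl acetate | C=C1CC[C@H](Br)[C@@](C)(O)CC[C@@H]2C(=O)CO[C@H](OC(C)=O)[C@@H]12
F0 | step 11 | none | none
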